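## Retrosynthetic overview

1. Feature: in the dibenzo[a,d]cycloheptane core, C10 (bearing ring B and aryl ring D) and C11 (bearing ring A and the 4-hydroxyphenyl group) are adjacent, each carries two aryl groups, and both lie ortho to the C5 methine joining rings A and B. The C10–C11 bond is cut back to two diaryl ketone carbons (McMurry), so the seven-membered ring is closed first.
2. The C5 carbinol of the diketone (set by oxazaborolidine reduction, carried as a silyl ether) is sacrificial. It directs syn hydrogenation of C10=C11 to the cis-diaryl unit, then leaves as an o-quinone methide that a 4-methoxybenzyl sulfonium ylide turns into the trans-dihydrofuran (second ring), with C10/C11 now controlling C5 and the furan carbon C2′.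
3. The diketone comes from a dibromobenzhydrol (aryl Grignard plus aldehyde) by two successive bromine–lithium exchanges with aryl aldehydes, then oxidation.
4. The right-hand (2S,3S)-2,3-diaryl-4-vinyl-2,3-dihydrobenzofuran (third ring, made separately by enantioselective rhodium-carbene C–H insertion) is joined by a Heck reaction with the ring D triflate; global O-demethylation ends the route.

Key step: step 11

## Remarks (assumptions)

- Labels: ring A is the dimethoxy ring bonded to C5 and C11; ring B is the ring bonded to C5 and C10 that carries the furan oxygen; ring D is the 2-oxygenated aryl on C10; C2′ is the furan carbon bearing the 4-methoxyphenyl group.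
- The ring D coupling handle is carried as a benzyl ether and made a triflate only after the hydrogenation, because an aryl halide would be at risk over palladium and hydrogen. The ring B phenol is carried as a silyl ether so that only the ring D oxygen is free when the triflate is made.
- Step 5 assumes the di-ortho-substituted ring B acts as the large group, and is written for the oxazaborolidine enantiomer that gives the (R)-carbinol. If the facial sense of step 12 proves opposite, the other catalyst enantiomer is used instead.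
- In step 23, the enantiomer of Rh2(PTAD)4 (PTAD = N-phthaloyl-(1-adamantyl)glycinate) that gives the (3S) series is the one used.
- Carbinols 12 and 16 are carried as epimer mixtures at the new carbinol carbons; these centres become ketones in step 10.

## Route

Step 1
Reactants: 1 1,2-dibromo-3,5-dimethoxybenzene; 2 2-bromo-3,5-dimethoxybenzaldehyde
Product: 4 (2-bromo-3,5-dimethoxyphenyl)(2-bromo-4,6-dimethoxyphenyl)methanol (racemic), via arylmagnesium chloride 3 (not isolated)
Conditions: i-PrMgCl·LiCl, THF, −15 °C; then 2, −15 → 0 °C; aq NH4Cl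
Reagents that add atoms: none
Why: Bromine–magnesium exchange occurs at the bromide flanked by the methoxy group (chelation and inductive stabilisation), and the ortho-bromoaryl Grignard reagent, stable below 0 °C, adds to the aldehyde (Grignard addition) to give the future C5 carbinol with both ring bromides in place.

Step 2
Reactants: 4 (2-bromo-3,5-dimethoxyphenyl)(2-bromo-4,6-dimethoxyphenyl)methanol
Product: 5 (2-bromo-3,5-dimethoxyphenyl)(2-bromo-4,6-dimethoxyphenyl)methanone
Conditions: Dess–Martin periodinane, CH2Cl2, rt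
Reagents that add atoms: none
Why: Dess–Martin oxidation of a benzhydrol to the benzophenone is reliable even with ortho substituents and touches neither aryl bromides nor methyl ethers.

Step 3
Reactants: 5 (2-bromo-3,5-dimethoxyphenyl)(2-bromo-4,6-dimethoxyphenyl)methanone
Product: 6 (2-bromo-3,5-dimethoxyphenyl)(2-bromo-6-hydroxy-4-methoxyphenyl)methanone
Conditions: BCl3, CH2Cl2, −78 → 0 °C; H2O
Reagents that add atoms: none
Why: Chelation-controlled demethylation: BCl3 bridges the ketone oxygen and the only ortho methoxy group (on ring B) in a six-membered chelate and cleaves that ether alone, which singles out the future furan oxygen.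

Step 4
Reactants: 6 (2-bromo-3,5-dimethoxyphenyl)(2-bromo-6-hydroxy-4-methoxyphenyl)methanone
Product: 7 (2-bromo-3,5-dimethoxyphenyl)[2-bromo-6-(tert-butyldimethylsilyloxy)-4-methoxyphenyl]methanone
Conditions: TBSOTf, 2,6-lutidine, CH2Cl2, 0 °C
Reagents that add atoms: tert-butyldimethylsilyl trifluoromethanesulfonate, CC(C)(C)[Si](C)(C)OS(=O)(=O)C(F)(F)F
Why: Silylation of the hydrogen-bonded phenol with the silyl triflate masks it against borane and organolithium reagents in the following steps.

Step 5
Reactants: 7 (2-bromo-3,5-dimethoxyphenyl)[2-bromo-6-(tert-butyldimethylsilyloxy)-4-methoxyphenyl]methanone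
Product: 8 (R)-(2-bromo-3,5-dimethoxyphenyl)[2-bromo-6-(tert-butyldimethylsilyloxy)-4-methoxyphenyl]methanol
Conditions: 2-methyl-CBS-oxazaborolidine (the enantiomer that leads to 8), BH3·SMe2, THF, 0 °C → rt; MeOH
Reagents that add atoms: none
Why: Corey–Bakshi–Shibata reduction: the oxazaborolidine binds the carbonyl lone pair on the side of the mono-ortho-substituted ring A and delivers hydride to one face, which sets C5 as R under catalyst control through the difference between the twisted di-ortho ring B and ring A.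

Step 6
Reactants: 8 (R)-(2-bromo-3,5-dimethoxyphenyl)[2-bromo-6-(tert-butyldimethylsilyloxy)-4-methoxyphenyl]methanol
Product: 9 tert-butyldimethylsilyl ether of 8 (C5 R; both ring bromides and the ring B aryl silyl ether retained)
Conditions: TBSOTf, 2,6-lutidine, CH2Cl2, 0 °C → rt
Reagents that add atoms: tert-butyldimethylsilyl trifluoromethanesulfonate, CC(C)(C)[Si](C)(C)OS(=O)(=O)C(F)(F)F
Why: Silyl triflate with a hindered base silylates the crowded benzhydrol without ionising it, so C5 keeps its configuration and cannot later close onto an ortho ketone.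

Step 7
Reactants: 9 bis-silyl dibromide (C5 R); 10 4-methoxybenzaldehyde
Product: 12 compound 9 with the ring A bromine replaced by CH(OH)(4-methoxyphenyl) (C5 R; new carbinol carbon as both epimers), via ring A aryllithium 11 (not isolated)
Conditions: n-BuLi (1.05 equiv), THF, −78 °C; then 10, −78 °C; aq NH4Cl
Reagents that add atoms: none
Why: Bromine–lithium exchange is selective for the ring A bromide, whose ortho methoxy group stabilises the aryllithium, and 1,2-addition to the aldehyde at −78 °C (before any retro-Brook silyl shift) installs the C11 carbon as a carbinol.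

Step 8
Reactants: 13 5-hydroxy-2-methoxybenzaldehyde
Product: 14 5-(benzyloxy)-2-methoxybenzaldehyde
Conditions: BnBr, K2CO3, DMF, rt
Reagents that add atoms: benzyl bromide, BrCc1ccccc1
Why: Williamson ether synthesis on the phenoxide gives the ring D building block with its future coupling position masked as a hydrogenolysable benzyl ether.

Step 9
Reactants: 12 ring A carbinol (C5 R); 14 5-(benzyloxy)-2-methoxybenzaldehyde
Product: 16 diol in which ring A carries CH(OH)(4-methoxyphenyl) and ring B carries CH(OH)[5-(benzyloxy)-2-methoxyphenyl] (C5 R; both new carbinol carbons as epimer mixtures), via dilithio species 15 (not isolated)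
Conditions: n-BuLi (2.1 equiv), THF, −78 °C; then 14, −78 °C; aq NH4Cl
Reagents that add atoms: none
Why: The first equivalent of n-butyllithium deprotonates the C11 carbinol and the second exchanges the ring B bromide, and 1,2-addition of this aryllithium to aldehyde 14 (an aldehyde is used so that no ketone is present for the second aryllithium to attack) installs the C10 carbon.

Step 10
Reactants: 16 diol (C5 R)
Product: 17 (R)-[2-(4-methoxybenzoyl)-3,5-dimethoxyphenyl]{2-[5-(benzyloxy)-2-methoxybenzoyl]-6-(tert-butyldimethylsilyloxy)-4-methoxyphenyl}methyl tert-butyldimethylsilyl ether (the diketone)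
Conditions: (n-Pr4N)RuO4 (cat.), N-methylmorpholine N-oxide, 4 Å MS, CH2Cl2, rt
Reagents that add atoms: none
Why: Ley–Griffith oxidation converts both diaryl carbinols into ketones under neutral conditions that leave the acid-sensitive benzhydryl silyl ether and C5 untouched, and it removes the two transient carbinol stereocentres.

Step 11
Reactants: 17 diketone (C5 R)
Product: 19 (5R)-10-[5-(benzyloxy)-2-methoxyphenyl]-5,6-bis(tert-butyldimethylsilyloxy)-1,3,8-trimethoxy-11-(4-methoxyphenyl)-5H-dibenzo[a,d][7]annulene, via titanium pinacolate 18 (not isolated)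
Conditions: TiCl4, Zn, pyridine, THF, reflux; 17 added by syringe pump over 12 h (final 2 mM)
Reagents that add atoms: none
Why: Low-valent titanium (from TiCl4 and zinc) transfers one electron to each diaryl ketone; the two ketyl radicals, held close because both aroyl groups sit ortho to the same C5 methine, couple at C10–C11 to titanium pinacolate 18, which is deoxygenated on the metal at reflux to the tetrasubstituted alkene. The closest known reaction type is the intramolecular McMurry coupling of bis(diaryl ketones) to cyclic tetraarylethylenes. The seven-membered carbocycle is closed by this carbonyl–carbonyl (pinacol-type) union with both new-bond carbons in the ring, and only the cis ring alkene is geometrically possible. No stereocentre is created, and C5 (R) is a spectator because the pyridine-buffered reagent should neither ionise the benzhydryl silyl ether nor touch the aryl silyl and benzyl ethers. The selectivity needed is intramolecular over intermolecular coupling, secured by slow addition at high dilution and by the pre-organisation of the two carbonyl groups.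

Step 12
Reactants: 19 dibenzocycloheptene (C5 R)
Product: 20 (5R,10S,11S)-5,6-bis(tert-butyldimethylsilyloxy)-10-(5-hydroxy-2-methoxyphenyl)-1,3,8-trimethoxy-11-(4-methoxyphenyl)-10,11-dihydro-5H-dibenzo[a,d][7]annulene
Conditions: H2 (60 bar), Pd(OH)2/C, EtOAc, 50 °C
Reagents that add atoms: none
Why: Heterogeneous syn hydrogenation should add both hydrogens to the convex face of the tub-shaped ring, anti to the pseudo-axial C5 silyloxy group, which sets C10 and C11 cis (10S,11S) with both aryl groups on the side of the silyloxy group, while the same catalyst hydrogenolyses the ring D benzyl ether.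

Step 13
Reactants: 20 ring D phenol (5R,10S,11S)
Product: 21 ring D trifluoromethanesulfonate of 20 (5R,10S,11S)
Conditions: PhNTf2, Et3N, DMAP (cat.), CH2Cl2, 0 °C → rt
Reagents that add atoms: N-phenylbis(trifluoromethanesulfonimide), O=S(=O)(N(c1ccccc1)S(=O)(=O)C(F)(F)F)C(F)(F)F
Why: Triflation of the only free phenol installs the Heck handle after the hydrogenation, so no differentiation from the still-silylated ring B oxygen is needed.

Step 14
Reactants: 21 bis-silyl triflate (5R,10S,11S)
Product: 22 (5R,10S,11S)-5,6-dihydroxy compound (ring B phenol and C5 carbinol free, ring D triflate retained)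
Conditions: Bu4NF, AcOH, THF, 0 °C → rt
Reagents that add atoms: none
Why: Acetic-acid-buffered fluoride cleaves the aryl and the benzhydryl silyl ethers (Si–F bond formation) while sparing the aryl triflate, which uncovers the o-hydroxybenzhydrol.

Step 15
Reactants: 22 o-hydroxybenzhydrol (5R,10S,11S)
Product: 23 C5 p-tolyl sulfone of 22 (C5 as a mixture of epimers; 10S,11S)
Conditions: sodium p-toluenesulfinate, HCO2H, CH2Cl2/H2O, rt
Reagents that add atoms: sodium p-toluenesulfinate, Cc1ccc(S(=O)[O-])cc1.[Na+]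
Why: Acid ionises the electron-rich o-hydroxybenzhydrol and the sulfinate captures the cation at sulfur (SN1 sulfonylation), giving a base-labile o-quinone methide precursor; C5 has done its relay work, so its scrambling does not matter.

Step 16
Reactants: 24 4-methoxybenzyl alcohol
Product: 25 1-(4-methoxybenzyl)tetrahydrothiophenium tetrafluoroborate
Conditions: tetrahydrothiophene, HBF4·OEt2, CH2Cl2, 0 °C → rt
Reagents that add atoms: tetrahydrothiophene, C1CCSC1; tetrafluoroboric acid, [H+].F[B-](F)(F)F
Why: The acid ionises the 4-methoxybenzyl alcohol and the sulfide traps the cation (S-alkylation), giving a crystalline sulfonium salt with a non-nucleophilic counter-ion.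

Step 17
Reactants: 23 sulfone (10S,11S); 25 1-(4-methoxybenzyl)tetrahydrothiophenium tetrafluoroborate
Product: 28 dihydrofuran-annulated triflate in which C5 and the ring B oxygen are bridged by C2′H(4-methoxyphenyl), trans across C5–C2′ (C5 S, C10 S, C11 S, C2′ S), via sulfonium ylide 26 (not isolated), via o-quinone methide 27 (not isolated)
Conditions: Cs2CO3, CH2Cl2, rt
Reagents that add atoms: none
Why: Cesium carbonate eliminates sulfinate to o-quinone methide 27 and forms ylide 26, whose carbon should add to C5 from the face opposite the cis aryl groups on C10 and C11 (setting C5 as S) before the phenoxide displaces tetrahydrothiophene with inversion to close the trans-dihydrofuran (C2′ S), a formal [4+1] annulation of Corey–Chaykovsky type.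

Step 18
Reactants: 29 2-bromo-4,6-dimethoxybenzaldehyde
Product: 30 2-bromo-6-hydroxy-4-methoxybenzaldehyde
Conditions: BCl3, CH2Cl2, −78 → 0 °C; H2O
Reagents that add atoms: none
Why: Chelation-controlled demethylation removes only the methyl ether ortho to the aldehyde, freeing the future furan oxygen of the right-hand unit.

Step 19
Reactants: 30 2-bromo-6-hydroxy-4-methoxybenzaldehyde; 31 4-methoxybenzyl chloride
Product: 32 2-bromo-4-methoxy-6-[(4-methoxybenzyl)oxy]benzaldehyde
Conditions: K2CO3, NaI (cat.), DMF, 50 °C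
Reagents that add atoms: none
Why: Williamson ether synthesis attaches the 4-methoxybenzyl group whose benzylic carbon later becomes C2 of the dihydrobenzofuran.

Step 20
Reactants: 32 2-bromo-4-methoxy-6-[(4-methoxybenzyl)oxy]benzaldehyde; 33 1-bromo-3,5-dimethoxybenzene
Product: 35 {2-bromo-4-methoxy-6-[(4-methoxybenzyl)oxy]phenyl}(3,5-dimethoxyphenyl)methanol (racemic), via arylmagnesium bromide 34 (not isolated)
Conditions: 33, Mg, THF, reflux; then 32, 0 °C → rt; aq NH4Cl
Reagents that add atoms: none
Why: Grignard addition of the unhindered aryl nucleophile to the di-ortho-substituted aldehyde gives the diaryl carbinol; the aryl bromide of 32 is inert to the Grignard reagent at this temperature.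

Step 21
Reactants: 35 diaryl carbinol
Product: 36 {2-bromo-4-methoxy-6-[(4-methoxybenzyl)oxy]phenyl}(3,5-dimethoxyphenyl)methanone
Conditions: Dess–Martin periodinane, CH2Cl2, rt
Reagents that add atoms: none
Why: Dess–Martin oxidation gives the diaryl ketone without cleaving the 4-methoxybenzyl ether.

Step 22
Reactants: 36 diaryl ketone
Product: 37 hydrazone of 36 (E/Z mixture)
Conditions: N2H4·H2O (excess), AcOH (cat.), n-BuOH, 110 °C
Reagents that add atoms: hydrazine hydrate, NN.O
Why: Acid-catalysed condensation with excess hydrazine at high temperature overcomes the hindrance of the di-ortho-substituted ketone and gives the N-unsubstituted hydrazone needed for diazo formation.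

Step 23
Reactants: 37 hydrazone
Product: 39 (2R,3S)-4-bromo-3-(3,5-dimethoxyphenyl)-6-methoxy-2-(4-methoxyphenyl)-2,3-dihydro-1-benzofuran (cis), via diaryldiazomethane 38 (not isolated)
Conditions: MnO2, CH2Cl2, 0 °C, filter; then Rh2(PTAD)4 (1 mol %, using the enantiomer that gives 3S), CH2Cl2, 0 °C → rt
Reagents that add atoms: none
Why: Manganese dioxide dehydrogenates the hydrazone to diaryldiazomethane 38, and the chiral dirhodium carboxylate turns it into a donor/donor carbene that inserts into the benzylic C–H bond of the 4-methoxybenzyl ether (1,5 C–H insertion), which forms the C2–C3 bond cis and sets C3 as S under catalyst control.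

Step 24
Reactants: 39 cis-dihydrobenzofuran (2R,3S)
Product: 40 (2S,3S)-4-bromo-3-(3,5-dimethoxyphenyl)-6-methoxy-2-(4-methoxyphenyl)-2,3-dihydro-1-benzofuran (trans)
Conditions: CF3CO2H, CH2Cl2, 0 °C → rt
Reagents that add atoms: none
Why: Acid reversibly ionises the C2–O bond to a 4-methoxybenzyl cation that recloses to the more stable trans isomer (thermodynamic epimerisation), inverting C2 to S while C3 is untouched.

Step 25
Reactants: 40 trans bromide (2S,3S)
Product: 41 (2S,3S)-3-(3,5-dimethoxyphenyl)-4-ethenyl-6-methoxy-2-(4-methoxyphenyl)-2,3-dihydro-1-benzofuran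
Conditions: vinylboronic acid pinacol ester, Pd(dppf)Cl2 (5 mol %), K2CO3, dioxane/H2O, 90 °C
Reagents that add atoms: 4,4,5,5-tetramethyl-2-vinyl-1,3,2-dioxaborolane, C=CB1OC(C)(C)C(C)(C)O1
Why: Suzuki–Miyaura coupling replaces the aryl bromide by the vinyl group without affecting the two benzylic stereocentres.

Step 26
Reactants: 28 annulated triflate; 41 4-vinyl dihydrobenzofuran
Product: 42 decamethyl ether of the target (E-stilbene between ring D and C4 of the right-hand benzofuran; all six stereocentres S)
Conditions: PdCl2(PPh3)2 (10 mol %), LiCl, Et3N, DMF, 100 °C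
Reagents that add atoms: none
Why: Mizoroki–Heck reaction: zerovalent palladium inserts into the aryl triflate (chloride keeps the neutral pathway), the aryl adds to the terminal vinyl carbon, and syn β-hydride elimination gives the E-alkene.

Step 27
Reactants: 42 decamethyl ether
Product: 43 target CNP0266373.2 (decaphenol)
Conditions: BBr3 (excess), CH2Cl2, −78 → 0 °C; MeOH, then H2O
Reagents that add atoms: none
Why: Boron tribromide cleaves all ten aryl methyl ethers (Lewis acid activation, bromide attack at methyl), and keeping the mixture cold with a methanol quench should leave the six stereocentres, both dihydrofurans and the E-alkene intact.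

## Compound list

1 | 1,2-dibromo-3,5-dimethoxybenzene | COc1cc(OC)c(Br)c(Br)c1 | starting material
2 | 2-bromo-3,5-dimethoxybenzaldehyde | COc1cc(OC)c(Br)c(C=O)c1 | starting material
3 | (2-bromo-4,6-dimethoxyphenyl)magnesium chloride | COc1cc(OC)c([Mg]Cl)c(Br)c1 | intermediate
4 | (2-bromo-3,5-dimethoxyphenyl)(2-bromo-4,6-dimethoxyphenyl)methanol, racemic | COc1cc(OC)c(Br)c(C(O)c2c(Br)cc(OC)cc2OC)c1 | intermediate
5 | (2-bromo-3,5-dimethoxyphenyl)(2-bromo-4,6-dimethoxyphenyl)methanone | COc1cc(OC)c(Br)c(C(=O)c2c(Br)cc(OC)cc2OC)c1 | intermediate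
6 | (2-bromo-3,5-dimethoxyphenyl)(2-bromo-6-hydroxy-4-methoxyphenyl)methanone | COc1cc(OC)c(Br)c(C(=O)c2c(Br)cc(OC)cc2O)c1 | intermediate
7 | (2-bromo-3,5-dimethoxyphenyl)[2-bromo-6-(tert-butyldimethylsilyloxy)-4-methoxyphenyl]methanone | COc1cc(OC)c(Br)c(C(=O)c2c(Br)cc(OC)cc2O[Si](C)(C)C(C)(C)C)c1 | intermediate
8 | (R)-(2-bromo-3,5-dimethoxyphenyl)[2-bromo-6-(tert-butyldimethylsilyloxy)-4-methoxyphenyl]methanol | Brc1c(OC)cc(OC)cc1[C@@H](O)c1c(O[Si](C)(C)C(C)(C)C)cc(OC)cc1Br | intermediate
9 | tert-butyldimethylsilyl ether of 8 (C5 R) | Brc1c(OC)cc(OC)cc1[C@@H](O[Si](C)(C)C(C)(C)C)c1c(O[Si](C)(C)C(C)(C)C)cc(OC)cc1Br | intermediate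
10 | 4-methoxybenzaldehyde | COc1ccc(C=O)cc1 | starting material
11 | ring A aryllithium derived from 9 | [Li]c1c(OC)cc(OC)cc1[C@@H](O[Si](C)(C)C(C)(C)C)c1c(O[Si](C)(C)C(C)(C)C)cc(OC)cc1Br | intermediate
12 | ring A (4-methoxyphenyl)hydroxymethyl compound (C5 R, carbinol epimers) | COc1ccc(C(O)c2c(OC)cc(OC)cc2[C@@H](O[Si](C)(C)C(C)(C)C)c2c(O[Si](C)(C)C(C)(C)C)cc(OC)cc2Br)cc1 | intermediate
13 | 5-hydroxy-2-methoxybenzaldehyde | COc1ccc(O)cc1C=O | starting material
14 | 5-(benzyloxy)-2-methoxybenzaldehyde | COc1ccc(OCc2ccccc2)cc1C=O | intermediate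
15 | dilithio species (lithium alkoxide at C11, aryllithium on ring B) | COc1ccc(C(O[Li])c2c(OC)cc(OC)cc2[C@@H](O[Si](C)(C)C(C)(C)C)c2c(O[Si](C)(C)C(C)(C)C)cc(OC)cc2[Li])cc1 | intermediate
16 | diol (C5 R, carbinol epimers) | COc1ccc(C(O)c2c(OC)cc(OC)cc2[C@@H](O[Si](C)(C)C(C)(C)C)c2c(O[Si](C)(C)C(C)(C)C)cc(OC)cc2C(O)c2cc(OCc3ccccc3)ccc2OC)cc1 | intermediate
17 | diketone, McMurry precursor (C5 R) | COc1ccc(C(=O)c2c(OC)cc(OC)cc2[C@@H](O[Si](C)(C)C(C)(C)C)c2c(O[Si](C)(C)C(C)(C)C)cc(OC)cc2C(=O)c2cc(OCc3ccccc3)ccc2OC)cc1 | intermediate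
18 | titanium pinacolate (cyclic titanium 10,11-diolate) | COc1ccc(C2(O[Ti]O3)c4c(OC)cc(OC)cc4[C@@H](O[Si](C)(C)C(C)(C)C)c4c(O[Si](C)(C)C(C)(C)C)cc(OC)cc4C23c2cc(OCc3ccccc3)ccc2OC)cc1 | intermediate
19 | (5R)-10-[5-(benzyloxy)-2-methoxyphenyl]-5,6-bis(tert-butyldimethylsilyloxy)-1,3,8-trimethoxy-11-(4-methoxyphenyl)-5H-dibenzo[a,d][7]annulene | COc1ccc(C=2c3c(OC)cc(OC)cc3[C@@H](O[Si](C)(C)C(C)(C)C)c3c(O[Si](C)(C)C(C)(C)C)cc(OC)cc3C=2c2cc(OCc3ccccc3)ccc2OC)cc1 | intermediate
20 | (5R,10S,11S)-10,11-dihydro ring D phenol | COc1ccc([C@H]2c3c(OC)cc(OC)cc3[C@@H](O[Si](C)(C)C(C)(C)C)c3c(O[Si](C)(C)C(C)(C)C)cc(OC)cc3[C@H]2c2cc(O)ccc2OC)cc1 | intermediate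
21 | (5R,10S,11S) ring D triflate | COc1ccc([C@H]2c3c(OC)cc(OC)cc3[C@@H](O[Si](C)(C)C(C)(C)C)c3c(O[Si](C)(C)C(C)(C)C)cc(OC)cc3[C@H]2c2cc(OS(=O)(=O)C(F)(F)F)ccc2OC)cc1 | intermediate
22 | (5R,10S,11S) o-hydroxybenzhydrol triflate | COc1ccc([C@H]2c3c(OC)cc(OC)cc3[C@@H](O)c3c(O)cc(OC)cc3[C@H]2c2cc(OS(=O)(=O)C(F)(F)F)ccc2OC)cc1 | intermediate
23 | C5 p-tolyl sulfone (C5 epimers; 10S,11S) | COc1ccc([C@H]2c3c(OC)cc(OC)cc3C(S(=O)(=O)c3ccc(C)cc3)c3c(O)cc(OC)cc3[C@H]2c2cc(OS(=O)(=O)C(F)(F)F)ccc2OC)cc1 | intermediate
24 | 4-methoxybenzyl alcohol | COc1ccc(CO)cc1 | starting material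
25 | 1-(4-methoxybenzyl)tetrahydrothiophenium tetrafluoroborate | COc1ccc(C[S+]2CCCC2)cc1.F[B-](F)(F)F | intermediate
26 | sulfonium ylide from 25 | COc1ccc([CH-][S+]2CCCC2)cc1 | intermediate
27 | o-quinone methide (C5=ring B exocyclic alkene; 10S,11S) | COc1ccc([C@H]2c3c(OC)cc(OC)cc3C=C3C(=O)C=C(OC)C=C3[C@H]2c2cc(OS(=O)(=O)C(F)(F)F)ccc2OC)cc1 | intermediate
28 | dihydrofuran-annulated triflate (C5 S, C10 S, C11 S, C2′ S) | COc1ccc([C@H]2c3c(OC)cc(OC)cc3[C@H]3c4c(cc(OC)cc4[C@H]2c2cc(OS(=O)(=O)C(F)(F)F)ccc2OC)O[C@@H]3c2ccc(OC)cc2)cc1 | intermediate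
29 | 2-bromo-4,6-dimethoxybenzaldehyde | COc1cc(Br)c(C=O)c(OC)c1 | starting material
30 | 2-bromo-6-hydroxy-4-methoxybenzaldehyde | COc1cc(O)c(C=O)c(Br)c1 | intermediate
31 | 4-methoxybenzyl chloride | COc1ccc(CCl)cc1 | starting material
32 | 2-bromo-4-methoxy-6-[(4-methoxybenzyl)oxy]benzaldehyde | COc1ccc(COc2cc(OC)cc(Br)c2C=O)cc1 | intermediate
33 | 1-bromo-3,5-dimethoxybenzene | COc1cc(Br)cc(OC)c1 | starting material
34 | (3,5-dimethoxyphenyl)magnesium bromide | COc1cc(OC)cc([Mg]Br)c1 | intermediate
35 | {2-bromo-4-methoxy-6-[(4-methoxybenzyl)oxy]phenyl}(3,5-dimethoxyphenyl)methanol, racemic | COc1ccc(COc2cc(OC)cc(Br)c2C(O)c2cc(OC)cc(OC)c2)cc1 | intermediate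
36 | {2-bromo-4-methoxy-6-[(4-methoxybenzyl)oxy]phenyl}(3,5-dimethoxyphenyl)methanone | COc1ccc(COc2cc(OC)cc(Br)c2C(=O)c2cc(OC)cc(OC)c2)cc1 | intermediate
37 | hydrazone of 36 | COc1ccc(COc2cc(OC)cc(Br)c2C(=NN)c2cc(OC)cc(OC)c2)cc1 | intermediate
38 | diaryldiazomethane from 37 | COc1ccc(COc2cc(OC)cc(Br)c2C(=[N+]=[N-])c2cc(OC)cc(OC)c2)cc1 | intermediate
39 | (2R,3S)-4-bromo-3-(3,5-dimethoxyphenyl)-6-methoxy-2-(4-methoxyphenyl)-2,3-dihydro-1-benzofuran (cis) | Brc1cc(OC)cc2c1[C@H](c1cc(OC)cc(OC)c1)[C@H](c1ccc(OC)cc1)O2 | intermediate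
40 | (2S,3S)-4-bromo-3-(3,5-dimethoxyphenyl)-6-methoxy-2-(4-methoxyphenyl)-2,3-dihydro-1-benzofuran (trans) | Brc1cc(OC)cc2c1[C@H](c1cc(OC)cc(OC)c1)[C@@H](c1ccc(OC)cc1)O2 | intermediate
41 | (2S,3S)-3-(3,5-dimethoxyphenyl)-4-ethenyl-6-methoxy-2-(4-methoxyphenyl)-2,3-dihydro-1-benzofuran | C=Cc1cc(OC)cc2c1[C@H](c1cc(OC)cc(OC)c1)[C@@H](c1ccc(OC)cc1)O2 | intermediate
42 | decamethyl ether of the target | COc1ccc([C@H]2c3c(OC)cc(OC)cc3[C@H]3c4c(cc(OC)cc4[C@H]2c2cc(/C=C/c4cc(OC)cc5c4[C@H](c4cc(OC)cc(OC)c4)[C@@H](c4ccc(OC)cc4)O5)ccc2OC)O[C@@H]3c2ccc(OC)cc2)cc1 | intermediate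
43 | target CNP0266373.2 | Oc1ccc([C@H]2c3c(O)cc(O)cc3[C@H]3c4c(cc(O)cc4[C@H]2c2cc(/C=C/c4cc(O)cc5c4[C@H](c4cc(O)cc(O)c4)[C@@H](c4ccc(O)cc4)O5)ccc2O)O[C@@H]3c2ccc(O)cc2)cc1 | target

## Step count and risks

Total step count: 27. Longest linear sequence: 17 steps (steps 1–7, 9–15, 17, 26, 27).

Steps most likely to fail:

1. Step 11 (McMurry closure). The two crowded ketyls may couple between molecules or stop at the pinacolate instead of being deoxygenated, and the Lewis-acidic titanium chlorides may ionise and reduce the benzhydryl silyl ether. The fallback separates coupling from deoxygenation. It sets out from 17: SmI2 (THF, rt, slow addition) should give the cis-10,11-diol F1 by intramolecular pinacol coupling. 1,1′-Thiocarbonyldiimidazole (DMAP, toluene, 90 °C) converts it into the cyclic thionocarbonate F2. Corey–Winter fragmentation with 1,3-dimethyl-2-phenyl-1,3,2-diazaphospholidine (40 °C) then returns to the route at 19.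

2. Step 12 (hydrogenation). Saturation of the tetrasubstituted tetraaryl alkene may be slow, so that under forcing conditions over palladium the benzhydryl C5–O bond is hydrogenolysed or the facial bias is lost. The fallback separates the two events. It sets out from 19: PtO2 with H2 (60 bar, EtOAc), which does not cleave benzylic C–O bonds, should give the saturated benzyl ether F3 with the same convex-face delivery. Transfer hydrogenolysis (Pd/C, 1,4-cyclohexadiene, EtOH, rt) then removes only the aryl benzyl ether and returns to the route at 20.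

3. Step 27 (global demethylation). Under BBr3 and the HBr it forms, the 2-aryl-dihydrofurans may open at C2–O, and the electron-rich stilbene may be protonated and cyclise onto the neighbouring 3,5-dioxygenated ring. The fallback moves the demethylation before the union, where no stilbene is present:
   - From 28: BBr3 gives the hexaphenol triflate F4, and Ac2O/pyridine gives the hexaacetate triflate F5.
   - From 40: BBr3 gives the tetraphenol bromide F6, Ac2O/pyridine gives the tetraacetate bromide F7, and Stille vinylation (tributyl(vinyl)tin, Pd(PPh3)4, toluene, 100 °C) gives the tetraacetate 4-vinyl compound F8.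
   - Heck coupling of F5 with F8 (PdCl2(PPh3)2, LiCl, Et3N, DMF) gives the decaacetate F9, and mild methanolysis (K2CO3, MeOH, 0 °C, degassed) returns to the route at 43.

Further compounds

F1 | step 11 | cis-10,11-diol from pinacol coupling of 17 (C5 R) | COc1ccc(C2(O)c3c(OC)cc(OC)cc3[C@@H](O[Si](C)(C)C(C)(C)C)c3c(O[Si](C)(C)C(C)(C)C)cc(OC)cc3C2(O)c2cc(OCc3ccccc3)ccc2OC)cc1
F2 | step 11 | cyclic 10,11-thionocarbonate of F1 | COc1ccc(C2(OC(=S)O3)c4c(OC)cc(OC)cc4[C@@H](O[Si](C)(C)C(C)(C)C)c4c(O[Si](C)(C)C(C)(C)C)cc(OC)cc4C23c2cc(OCc3ccccc3)ccc2OC)cc1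
F3 | step 12 | (5R,10S,11S)-10,11-dihydro compound with the ring D benzyl ether intact | COc1ccc([C@H]2c3c(OC)cc(OC)cc3[C@@H](O[Si](C)(C)C(C)(C)C)c3c(O[Si](C)(C)C(C)(C)C)cc(OC)cc3[C@H]2c2cc(OCc3ccccc3)ccc2OC)cc1
F4 | step 27 | hexaphenol triflate from 28 | Oc1ccc([C@H]2c3c(O)cc(O)cc3[C@H]3c4c(cc(O)cc4[C@H]2c2cc(OS(=O)(=O)C(F)(F)F)ccc2O)O[C@@H]3c2ccc(O)cc2)cc1
F5 | step 27 | hexaacetate triflate | CC(=O)Oc1ccc([C@H]2c3c(OC(C)=O)cc(OC(C)=O)cc3[C@H]3c4c(cc(OC(C)=O)cc4[C@H]2c2cc(OS(=O)(=O)C(F)(F)F)ccc2OC(C)=O)O[C@@H]3c2ccc(OC(C)=O)cc2)cc1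
F6 | step 27 | tetraphenol bromide from 40 | Brc1cc(O)cc2c1[C@H](c1cc(O)cc(O)c1)[C@@H](c1ccc(O)cc1)O2
F7 | step 27 | tetraacetate bromide | Brc1cc(OC(C)=O)cc2c1[C@H](c1cc(OC(C)=O)cc(OC(C)=O)c1)[C@@H](c1ccc(OC(C)=O)cc1)O2
F8 | step 27 | tetraacetate 4-vinyl dihydrobenzofuran | C=Cc1cc(OC(C)=O)cc2c1[C@H](c1cc(OC(C)=O)cc(OC(C)=O)c1)[C@@H](c1ccc(OC(C)=O)cc1)O2
F9 | step 27 | decaacetate of the target | CC(=O)Oc1ccc([C@H]2c3c(OC(C)=O)cc(OC(C)=O)cc3[C@H]3c4c(cc(OC(C)=O)cc4[C@H]2c2cc(/C=C/c4cc(OC(C)=O)cc5c4[C@H](c4cc(OC(C)=O)cc(OC(C)=O)c4)[C@@H](c4ccc(OC(C)=O)cc4)O5)ccc2OC(C)=O)O[C@@H]3c2ccc(OC(C)=O)cc2)cc1
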